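In a one-step world each charged molecule of other conformer ends as isomer of the product and each molecule of substrate as target, so the charges give the outcome.

| flask | substrate | other conformer | remark | time |
|---|---|---|---|---|
| Wednesday's | 0.20 M | 0.10 M | run made earlier |  |
| Sunday's | 0.20 M | 0.40 M | run made earlier |  |
| Monday's | 0.10 M | 0.20 M | run made earlier |  |
| flask | 0.20 M | 0.200 M |  | 4.0 d |

| run | time / d | target / % | isomer of the product / % | substrate / % |
|---|---|---|---|---|
| Wednesday's | 0.625 | 31.2 | 4.4 | 27.5 |
| Wednesday's | 1.67 | 39.6 | 5.2 | 4.7 |
| Wednesday's | 3.00 | 35.8 | 6.2 | 1.0 |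
| Wednesday's | 5.00 | 27.4 | 6.6 | 0.5 |
| Sunday's | 0.625 | 16.4 | 8.1 | 15.7 |
| Sunday's | 1.67 | 22.1 | 11.0 | 4.0 |
| Sunday's | 3.00 | 20.7 | 10.0 | 0.4 |
| Sunday's | 5.00 | 15.6 | 10.8 | 0.2 |
| Monday's | 1.25 | 24.6 | 9.3 | 7.7 |
| Monday's | 2.50 | 24.8 | 10.1 | 1.1 |
| Monday's | 4.00 | 20.9 | 10.7 | 0.8 |
| Monday's | 5.00 | 19.1 | 11.1 | 0 |

(scatter of a reading: 0.5 percentage points)

- percentages count the substrate that a species holds: one side product or homo dimer counts as two
- on the list of suspects stand: substrate -> target; other conformer <-> third conformer; 2 substrate -> homo dimer; third conformer -> third product; substrate <-> other conformer; substrate + target -> side product; other conformer -> isomer of the product; target -> over-reaction product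

- ratio of target to isomer of the product at 40 min
- ratio of target to isomer of the product at 4.0 d
- which of target and isomer of the product there is more of at 4.0 d

The first chemist takes that view of the new flask. With 0.20 M of substrate and 0.200 M of other conformer, isomer should reach 50.0% of the charge. Target in Wednesday's run read 39.6% at 1.67 d and 27.4% at 5.00 d, less than that share, so she expects isomer to lead at 4.0 d.

The second chemist answers from the readings. From Wednesday's run to Sunday's, substrate stays at 0.20 M while other conformer rises by 0.300 M, and isomer at 5.00 d goes from 0.0198 M to 0.0648 M. Call φ the catch, the isomer formed per unit of other conformer charged, a branching fraction: φ = 0.150. The rest of Wednesday's isomer gives λ = 0.0240 per unit of substrate charged. Both are readings, with their scatter.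

Monday's run, unused so far, is a check: φ and λ give 10.8% of its charge, and it read 11.1%. Isomer barely moves late, 6.2% to 6.6% on Wednesday, so my reckoning for the flask is 8.70%. That is less than the first chemist's share, and less than even the last target reading of Sunday's run, 15.6%, so I expect target to lead in the new flask.

The forecast stands on the second chemist's side: a ratio of target to isomer of 4 at 40 min and 2.9 at 4.0 d, with target ahead, since “most of the other conformer leaks elsewhere”.

The flask gives 3.07 at 40 min and 2.97 at 4.0 d, with target ahead, 24.8% against 8.35%; the forecast's early ratio stands too high.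

    substrate → target (k = 1.50 × 10⁻⁵ /s)
    other conformer ⇌ third conformer (K = 1.40, k = 4.90 × 10⁻⁵ /s)
    2 substrate → homo dimer (k = 2.10 × 10⁻⁸ /M/s)
    third conformer → third product (k = 3.30 × 10⁻⁵ /s)
    substrate ⇌ other conformer (K = 0.360, k = 1.80 × 10⁻⁶ /s)
    substrate + target → side product (k = 2.80 × 10⁻⁵ /M/s)
    other conformer → isomer of the product (k = 5.10 × 10⁻⁶ /s)
    target → over-reaction product (k = 1.60 × 10⁻⁶ /s)

The first chemist's lead comes true later: at 40.0 d this flask holds target 0.172% and isomer 8.36%, more isomer than target. Against my 8.70% for isomer, the flask holds 8.35% at 4.00 d. For the same flask with 0.80 M of other conformer, φ and λ give 12.5%, and that flask holds 12.5% at 4.00 d.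

The numbers in the tables come from a simulation with made-up constants; the scatter is artificial.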